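**The decision.** If the catalyst in this flask is fading, waiting gains little and a fresh charge gains much, so the choice at 8.0 d hangs on how much conversion the charge still holds.

the same everywhere: free catalyst 1 mol%
- alpha: starting material 10 mM; second substrate 1 equiv; reagent 1.3 equiv; the very flask that is asked about, followed so far
- epsilon: starting material 15 mM; second substrate 1 equiv; reagent 1.3 equiv; run made earlier
- flask: starting material 10 mM; second substrate 1.00 equiv; reagent 1.30 equiv; time 8.0 d

| run | time / h | target / % | starting material / % |
|---|---|---|---|
| alpha | 20.0 | 22.2 | 77.6 |
| alpha | 40.0 | 34.1 | 64.6 |
| alpha | 72.0 | 46.6 | 53.3 |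
| alpha | 96.0 | 49.8 | 47.7 |
| alpha | 120 | 54.5 | 44.3 |
| alpha | 144 | 55.6 | 42.1 |
| epsilon | 1.33 | 2.6 | 97.0 |
| epsilon | 2.00 | 4.5 | 96.0 |
| epsilon | 3.00 | 5.6 | 93.7 |
| epsilon | 5.00 | 9.3 | 89.6 |
| epsilon | 6.00 | 10.9 | 88.6 |
| epsilon | 10.0 | 16.9 | 83.0 |
| epsilon | 15.0 | 22.0 | 76.4 |

(readings scatter by 0.5 percentage points)

- autumn: at 8.0 d add free catalyst, 100% of the amount charged, then wait 4.0 d
- noon: at 8.0 d add reagent, 50.0% of the amount charged, then wait 4.0 d
- dusk: at 8.0 d add starting material, 50.0% of the amount charged, then wait 4.0 d
- dawn: change nothing and wait 4.0 d more

* target, in percent of the starting material first charged, at 8.0 d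
* what to do for the largest gain in target; "none" if nothing gains more than 2 percentage points (autumn / noon / dusk / dawn / none)
* target present, in percent of the starting material first charged, after dusk
* target present, in percent of the starting material first charged, after dawn

- the volume of additions can be left aside
- a reading or a percentage of target counts all its forms, free or not

**The reach.** Take the natural log of starting material charged over starting material left: with a reaction first order in starting material, this is the time integral of the pseudo-first-order rate constant. In the alpha run it gains 0.111 from 72.0 h to 96.0 h and 0.0509 from 120 h to 144 h, two steps of 24.0 h later. Each step therefore gains 0.677 of the one before. The steps still to come add 0.107 to the last reading, giving 0.972: the reach of the charge, the final value of that log. It is a reading and carries the scatter. In the epsilon run, every charge is 1.50 times alpha's, and up to its last reading the log climbs 1.42 times as fast per hour as in alpha's first reading; that is an early speed, and it gives no reach for the epsilon run.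

**The reckoning.** At 8.0 d, 0.0491 of the reach is unspent, putting starting material near 39.7%. Target was 96.0% of the starting material consumed at the last reading, so it stands near 57.9%. In 4.0 d more, the old charge spends 0.0387. Dawn thus gains 1.5 percentage points, less than the margin, and dusk gains 3.3 points. A fresh charge adds 0.767, if it fades alike, so autumn gains 21 points, more than either. The reagent charge is 2.16 times the starting material consumed, so noon is not expected to help. The next addition is catalyst.

**The forecast.** It also chose autumn, saying “the catalyst is dying”. Its 58.5%, 62% after dusk and 60% after dawn stand slightly above this reckoning's 57.9%, 61.2% and 59.4%.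

**The result.** The flask gives 57.7%, 60.6% after dusk and 58.8% after dawn. The best move is autumn, gaining 18 points, against 3 points for dusk, 1.1 points for dawn and 0.66 points for noon.

    starting material + free catalyst ⇌ catalyst intermediate A (K = 570 L mol⁻¹, k = 440 L mol⁻¹ h⁻¹)
    reagent + catalyst intermediate A → free catalyst + target (k = 280 L mol⁻¹ h⁻¹)
    second substrate + free catalyst ⇌ catalyst intermediate B (K = 58.0 L mol⁻¹, k = 610 L mol⁻¹ h⁻¹)
    reagent + catalyst intermediate B → free catalyst + second product (k = 170 L mol⁻¹ h⁻¹)
    second substrate + catalyst intermediate B → spent catalyst (k = 7.90 L mol⁻¹ h⁻¹)
    crystals ⇌ target, rate k6*(cs6 - [target]) while solid is left; crystals form when [target] > cs6 (solubility = 0.750 mM, k = 2.40 h⁻¹)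
    reagent + target → over-reaction product (k = 0.350 L mol⁻¹ h⁻¹)

Taken forward alone, starting material uses free catalyst at 0.72 of the rate of second substrate at the start, and at 0.56 after 31.3 h. At 192 h, spent catalyst is 91.4% of the catalyst charged, while starting material stands at 38.9% and reagent at 36.4%, and the log has reached 0.944, which is 97.1% of the reach.

**A neighbour.** If each portion of catalyst carried the same reach, a neighbour flask with 4 mol% of free catalyst would have a reach of 3.89, which points to starting material near 2.04%. That neighbour flask computes to 6.5% starting material and 92.4% target, a log of 2.73, which is less than that estimate, with reagent down to 2.8% of its charge.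

The data were generated by integration with made-up constants.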